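The dihydropyran ring (chroman numbering) has one feature on which everything rests: the C3 carbinol sits between benzylic C4 and the gem-dimethyl carbon C2. It can therefore be read as an oxidised secondary boronate, and C3–C4 as a vinyl group on boron. One palladium-catalysed enantioselective conjunctive cross-coupling joins three pieces: aryl carbon C4a bonds to the vinyl terminus C4 while an isopropenyl group (C2 and its methyl carbons) migrates from boron to C3, which fixes the (R) centre under ligand control. The precursors are a bis(alkenyl) pinacol borate, made in the flask, and a 3-bromoacetophenone carrying the full oxygenation of ring A. Oxidation, pyran closure at O1–C2, Claisen–Schmidt condensation and MOM removal finish the route.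

Key step: step 4

Remark on the chemistry: the pyran part is numbered as a chroman (O1, C2, C3, C4, C4a … C8a) and the open-chain precursors as acetophenones (C1'–C6'). Compounds 1, 8, 9 and 16 are taken as commercially available. The sense of induction of the MandyPhos ligand is not assumed; the antipode that should give the (R)-boronate is to be fixed on a model aryl bromide.

Step 1
Reactants: 1 1-(2,4-dihydroxy-6-methoxyphenyl)ethanone; 2 chloromethyl methyl ether
Product: 3 1-[2-hydroxy-6-methoxy-4-(methoxymethoxy)phenyl]ethanone
Conditions: K2CO3 (1.5 equiv), acetone, 0 °C to rt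
Reagents that add atoms: chloromethyl methyl ether, COCCl
Why: Williamson-type O-alkylation should occur only at the 4'-hydroxyl because the 2'-hydroxyl is tied up in a hydrogen bond to the acetyl carbonyl and is much less acidic and nucleophilic.

Step 2
Reactants: 3 1-[2-hydroxy-6-methoxy-4-(methoxymethoxy)phenyl]ethanone; 4 N-bromosuccinimide
Product: 5 1-[3-bromo-2-hydroxy-6-methoxy-4-(methoxymethoxy)phenyl]ethanone
Conditions: NBS (1.0 equiv), CH2Cl2, −20 to 0 °C, dark
Reagents that add atoms: N-bromosuccinimide, O=C1CCC(=O)N1Br
Why: Electrophilic aromatic bromination should go to C3', the position ortho to the free hydrogen-bonded phenol, as halogenations of 2'-hydroxy-4',6'-dialkoxyacetophenones generally do, and one equivalent of NBS at low temperature should hold back attack at C5' and double bromination.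

Step 3
Reactants: 5 1-[3-bromo-2-hydroxy-6-methoxy-4-(methoxymethoxy)phenyl]ethanone; 6 acetic anhydride
Product: 7 2-acetyl-6-bromo-3-methoxy-5-(methoxymethoxy)phenyl acetate
Conditions: Ac2O, pyridine, DMAP (cat.), rt
Reagents that add atoms: acetic anhydride, CC(=O)OC(C)=O
Why: DMAP-catalysed O-acylation masks the acidic phenol, which would otherwise protonate the boron ate complex of step 4, as an ester that the alkaline peroxide work-up of that step removes again.

Step 4
Reactants: 7 2-acetyl-6-bromo-3-methoxy-5-(methoxymethoxy)phenyl acetate; 8 2-ethenyl-4,4,5,5-tetramethyl-1,3,2-dioxaborolane (vinylboronic acid pinacol ester); 9 isopropenylmagnesium bromide; 10 hydrogen peroxide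
Product: 13 1-[2-hydroxy-3-[(2R)-2-hydroxy-3-methylbut-3-en-1-yl]-6-methoxy-4-(methoxymethoxy)phenyl]ethanone, via boron ate complex 11 (not isolated), via allyl boronate 12 (not isolated)
Conditions: 8 (1.3 equiv), 9 (1.2 equiv), THF, 0 °C to rt; then 7, NaOTf, Pd(OAc)2 (3 mol %), MandyPhos ligand (3.6 mol %, antipode chosen for the (R) product), THF, 60 °C; then 3 M NaOH, 30% H2O2, 0 °C
Reagents that add atoms: vinylboronic acid pinacol ester, C=CB1OC(C)(C)C(C)(C)O1; isopropenylmagnesium bromide, CC(=C)[Mg]Br; hydrogen peroxide, OO
Why: Isopropenylmagnesium bromide adds to the boron of 8 to give the bis(alkenyl) ate complex 11; zerovalent palladium inserts into the C–Br bond of 7, the cationic aryl complex of divalent palladium binds the unsubstituted vinyl group of 11, and this π-activation triggers a 1,2-metallate shift of the isopropenyl group from boron to C3 (new C3–C2 bond) anti to palladium, after which reductive elimination forms the C4–C4a bond. The closest known reaction type is the palladium-catalysed enantioselective conjunctive cross-coupling of bis(alkenyl) borates with aryl electrophiles, with NaOTf to activate the Grignard-derived ate complex and to scavenge halide. No ring is closed in this step. The C3 stereocentre is set by the chiral MandyPhos–palladium complex, which differentiates the two faces of the bound vinyl group (catalyst control), and the alkaline peroxide oxidation then replaces boron by oxygen with retention. The step needs selectivity between the two alkenyl groups, secured because palladium binds the less hindered vinyl group while the α-substituted isopropenyl group is the better migrating group, and it needs the metallate shift to outrun direct Suzuki-type transfer, which the bisphosphine ligand and the triflate additive should favour. The same NaOH/H2O2 treatment cleaves the aryl acetate and frees the phenol at C8a for the ring closure, and it is kept short and cold so that the hindered ketone is not attacked in a Dakin oxidation.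

Step 5
Reactants: 13 1-[2-hydroxy-3-[(2R)-2-hydroxy-3-methylbut-3-en-1-yl]-6-methoxy-4-(methoxymethoxy)phenyl]ethanone
Product: 15 1-[(3R)-3-hydroxy-7-methoxy-5-(methoxymethoxy)-2,2-dimethyl-3,4-dihydro-2H-chromen-8-yl]ethanone, via organomercurial 14 (not isolated)
Conditions: Hg(OAc)2 (1.1 equiv), THF, rt; then NaBH4 (0.5 equiv), 3 M NaOH, −10 °C, short contact
Reagents that add atoms: none
Why: Intramolecular oxymercuration of the 1,1-disubstituted alkene by the only free phenol should close the pyran ring in the 6-exo-trig Markovnikov sense (O1 to the tertiary carbon C2), and reductive demercuration turns the CH2Hg group into the second methyl group without touching C3 or the MOM ether.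

Step 6
Reactants: 15 1-[(3R)-3-hydroxy-7-methoxy-5-(methoxymethoxy)-2,2-dimethyl-3,4-dihydro-2H-chromen-8-yl]ethanone; 16 4-(methoxymethoxy)benzaldehyde
Product: 18 (E)-1-[(3R)-3-hydroxy-7-methoxy-5-(methoxymethoxy)-2,2-dimethyl-3,4-dihydro-2H-chromen-8-yl]-3-[4-(methoxymethoxy)phenyl]prop-2-en-1-one, via aldol adduct 17 (not isolated)
Conditions: KOH (50% aq), EtOH, rt
Reagents that add atoms: 4-(methoxymethoxy)benzaldehyde, COCOc1ccc(C=O)cc1
Why: Claisen–Schmidt condensation (crossed aldol addition, then E1cB loss of water) should give the conjugated enone as the thermodynamically favoured E isomer, since the methyl ketone is the only enolisable partner and the aldehyde cannot enolise.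

Step 7
Reactants: 18 (E)-1-[(3R)-3-hydroxy-7-methoxy-5-(methoxymethoxy)-2,2-dimethyl-3,4-dihydro-2H-chromen-8-yl]-3-[4-(methoxymethoxy)phenyl]prop-2-en-1-one
Product: 19 (E)-1-[(3R)-3,5-dihydroxy-7-methoxy-2,2-dimethyl-3,4-dihydro-2H-chromen-8-yl]-3-(4-hydroxyphenyl)prop-2-en-1-one (CNP0122093.3)
Conditions: 3 M HCl, MeOH, 50 °C
Reagents that add atoms: none
Why: Acid-catalysed acetal exchange with methanol cleaves both MOM ethers, while the tertiary alkyl aryl ether of the pyran ring, the enone and the secondary alcohol at C3 are inert to dilute methanolic HCl.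

Compound list
1 | 1-(2,4-dihydroxy-6-methoxyphenyl)ethanone (2',4'-dihydroxy-6'-methoxyacetophenone) | CC(=O)c1c(O)cc(O)cc1OC | starting material
2 | chloromethyl methyl ether | COCCl | starting material
3 | 1-[2-hydroxy-6-methoxy-4-(methoxymethoxy)phenyl]ethanone | CC(=O)c1c(O)cc(OCOC)cc1OC | intermediate
4 | N-bromosuccinimide | O=C1CCC(=O)N1Br | starting material
5 | 1-[3-bromo-2-hydroxy-6-methoxy-4-(methoxymethoxy)phenyl]ethanone | CC(=O)c1c(O)c(Br)c(OCOC)cc1OC | intermediate
6 | acetic anhydride | CC(=O)OC(C)=O | starting material
7 | 2-acetyl-6-bromo-3-methoxy-5-(methoxymethoxy)phenyl acetate | CC(=O)Oc1c(Br)c(OCOC)cc(OC)c1C(C)=O | intermediate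
8 | 2-ethenyl-4,4,5,5-tetramethyl-1,3,2-dioxaborolane (vinylboronic acid pinacol ester) | C=CB1OC(C)(C)C(C)(C)O1 | starting material
9 | isopropenylmagnesium bromide | CC(=C)[Mg]Br | starting material
10 | hydrogen peroxide | OO | starting material
11 | bromomagnesium ethenyl(prop-1-en-2-yl)(pinacolato)borate (boron ate complex) | C=C[B-]1(C(C)=C)OC(C)(C)C(C)(C)O1.[Mg+]Br | intermediate (not isolated)
12 | 2-acetyl-3-methoxy-5-(methoxymethoxy)-6-[(2R)-3-methyl-2-(4,4,5,5-tetramethyl-1,3,2-dioxaborolan-2-yl)but-3-en-1-yl]phenyl acetate (allyl boronate) | CC(=O)Oc1c(C[C@@H](B2OC(C)(C)C(C)(C)O2)C(C)=C)c(OCOC)cc(OC)c1C(C)=O | intermediate (not isolated)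
13 | 1-[2-hydroxy-3-[(2R)-2-hydroxy-3-methylbut-3-en-1-yl]-6-methoxy-4-(methoxymethoxy)phenyl]ethanone | CC(=O)c1c(O)c(C[C@@H](O)C(C)=C)c(OCOC)cc1OC | intermediate
14 | [(3R)-8-acetyl-3-hydroxy-7-methoxy-5-(methoxymethoxy)-2-methyl-3,4-dihydro-2H-chromen-2-yl]methylmercury acetate, mixture of epimers at C2 (organomercurial) | CC(=O)c1c(OC)cc(OCOC)c2c1OC(C)(C[Hg]OC(C)=O)[C@H](O)C2 | intermediate (not isolated)
15 | 1-[(3R)-3-hydroxy-7-methoxy-5-(methoxymethoxy)-2,2-dimethyl-3,4-dihydro-2H-chromen-8-yl]ethanone | CC(=O)c1c(OC)cc(OCOC)c2c1OC(C)(C)[C@H](O)C2 | intermediate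
16 | 4-(methoxymethoxy)benzaldehyde | COCOc1ccc(C=O)cc1 | starting material
17 | 3-hydroxy-1-[(3R)-3-hydroxy-7-methoxy-5-(methoxymethoxy)-2,2-dimethyl-3,4-dihydro-2H-chromen-8-yl]-3-[4-(methoxymethoxy)phenyl]propan-1-one, mixture of epimers at the new carbinol (aldol adduct) | COCOc1ccc(C(O)CC(=O)c2c(OC)cc(OCOC)c3c2OC(C)(C)[C@H](O)C3)cc1 | intermediate (not isolated)
18 | (E)-1-[(3R)-3-hydroxy-7-methoxy-5-(methoxymethoxy)-2,2-dimethyl-3,4-dihydro-2H-chromen-8-yl]-3-[4-(methoxymethoxy)phenyl]prop-2-en-1-one | COCOc1ccc(/C=C/C(=O)c2c(OC)cc(OCOC)c3c2OC(C)(C)[C@H](O)C3)cc1 | intermediate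
19 | (E)-1-[(3R)-3,5-dihydroxy-7-methoxy-2,2-dimethyl-3,4-dihydro-2H-chromen-8-yl]-3-(4-hydroxyphenyl)prop-2-en-1-one | COc1cc(O)c2c(c1C(=O)/C=C/c1ccc(O)cc1)OC(C)(C)[C@H](O)C2 | target

Total step count: 7
Longest linear sequence: 7 steps (1 to 19)

Steps most likely to fail

1. Step 4. Oxidative addition at the electron-rich, di-ortho-substituted bromide may be slow, so that direct transfer of an alkenyl group from boron to palladium or β-hydride elimination overtakes the metallate shift. Facial selectivity at the bound vinyl group may also be poor with so hindered an aryl group, and the free o-hydroxy ketone may be over-oxidised in the peroxide work-up. The fallback gives up the boron-based assembly and builds the pyran ring by known chromene chemistry; it sets out from 3 and comes back to the route at 15. Condensation of phenol 3 with 3-methylbut-2-enal (ethylenediammonium diacetate, xylene, reflux; aldol-type attack at C3', the only carbon ortho to the free phenol, then oxa-6π electrocyclisation) should give 1-[7-methoxy-5-(methoxymethoxy)-2,2-dimethyl-2H-chromen-8-yl]ethanone F1. Jacobsen–Katsuki epoxidation of this cis-alkene ((R,R)-N,N'-bis(3,5-di-tert-butylsalicylidene)-1,2-cyclohexanediaminomanganese chloride, a complex of trivalent manganese, NaOCl, 4-phenylpyridine N-oxide, CH2Cl2, 0 °C; the antipode is used if a model shows the opposite sense) should give the (3R,4R)-3,4-epoxide of that chromene F2. Hydrogenolysis of the benzylic C4–O bond alone (H2, Pd/C, EtOAc, rt) then leaves the C3–O bond and its configuration untouched and delivers 15.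

2. Step 2. Site selectivity between C3' and C5' may be poor, because both positions are activated by three oxygen substituents, and a second bromination may follow. The fallback moves the halogenation ahead of the differentiation of the hydroxyls and changes the halogen, so that site control rests on the position between two free hydroxyls of a resorcinol instead of on ortho-direction by one phenol; it sets out from 1 and comes back to the route at 12. Iodination of 1 (I2, HIO3, aqueous EtOH, rt) should give 1-(2,4-dihydroxy-3-iodo-6-methoxyphenyl)ethanone F3. Selective protection of the 4'-hydroxyl as in step 1 should give 1-[2-hydroxy-3-iodo-6-methoxy-4-(methoxymethoxy)phenyl]ethanone F4, and acetylation as in step 3 should give 2-acetyl-6-iodo-3-methoxy-5-(methoxymethoxy)phenyl acetate F5. This iodide takes the place of 7 in the conjunctive coupling of step 4 and gives the same allyl boronate 12.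

3. Step 5. The borohydride used for demercuration may reduce the aryl ketone, the β-aryloxyalkyl radical formed on demercuration may fragment with loss of the phenol, or closure may stall because the phenol is hydrogen-bonded to the ketone. The fallback replaces mercury and hydride by a selenium-triggered closure followed by a radical reduction with a tin hydride, which brings no hydride reagent near the ketone; it sets out from 13 and comes back to the route at 15. Selenoetherification (N-(phenylseleno)phthalimide, CH2Cl2, 0 °C) should give 1-[(3R)-3-hydroxy-7-methoxy-5-(methoxymethoxy)-2-methyl-2-(phenylselanylmethyl)-3,4-dihydro-2H-chromen-8-yl]ethanone F6 as a mixture of epimers at C2. Reductive removal of selenium (Bu3SnH, AIBN, toluene, 80 °C) then converts the CH2SePh group into the second methyl group and gives 15.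

Further compounds
F1 | step 4 | 1-[7-methoxy-5-(methoxymethoxy)-2,2-dimethyl-2H-chromen-8-yl]ethanone | CC(=O)c1c(OC)cc(OCOC)c2c1OC(C)(C)C=C2
F2 | step 4 | 1-[(3R,4R)-3,4-epoxy-7-methoxy-5-(methoxymethoxy)-2,2-dimethyl-3,4-dihydro-2H-chromen-8-yl]ethanone | CC(=O)c1c(OC)cc(OCOC)c2c1OC(C)(C)[C@@H]3O[C@@H]32
F3 | step 2 | 1-(2,4-dihydroxy-3-iodo-6-methoxyphenyl)ethanone | CC(=O)c1c(O)c(I)c(O)cc1OC
F4 | step 2 | 1-[2-hydroxy-3-iodo-6-methoxy-4-(methoxymethoxy)phenyl]ethanone | CC(=O)c1c(O)c(I)c(OCOC)cc1OC
F5 | step 2 | 2-acetyl-6-iodo-3-methoxy-5-(methoxymethoxy)phenyl acetate | CC(=O)Oc1c(I)c(OCOC)cc(OC)c1C(C)=O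
F6 | step 5 | 1-[(3R)-3-hydroxy-7-methoxy-5-(methoxymethoxy)-2-methyl-2-(phenylselanylmethyl)-3,4-dihydro-2H-chromen-8-yl]ethanone, mixture of epimers at C2 | CC(=O)c1c(OC)cc(OCOC)c2c1OC(C)(C[Se]c3ccccc3)[C@H](O)C2
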